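**Plan**

- Cuts (isochromene numbering of the target: C1, O2, C3, C4, C4a, C5–C8, C8a): the enol-ether bond C1–O2 and the ring-fusion bond C4a–C8a are cut together, which opens both rings to one acyclic chain, the enaminone–ynone–alcohol 23. Further cuts at C1–C8a, the C7–O ester bond, C8–C8a and C6–C7 lead back to (S)-lactic acid, (R)-pent-4-yn-2-ol and oleoyl chloride.
- Forward: the chain is joined by an aldol reaction at the lactate carbon (C6–C7), converted to the methyl ketone (C8–C8a), O-oleoylated, aminomethylenated (C1) and oxidised at C6. In the last step the carbocycle closes first (C4a–C8a) and the pyran ring second (C1–O2).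
- Enabling feature: the O2–C1H=C8a–C8=O unit of the pyran ring is a vinylogous ester, a masked formyl ketone whose C8a is a carbon nucleophile while C1 carries an amine. C4a is the β-carbon of the C6 enone (an ynone in the precursor). C7 is quaternary, so the 6,8-dione cannot enolise and C8a is the only carbon nucleophile; the C3 oxygen is six atoms from C1 once the carbocycle exists.
- Stereochemistry: C3 (R) comes with (R)-pent-4-yn-2-ol and is never touched. C7 (R) comes from (S)-lactic acid by self-regeneration of the stereocentre (aldol anti to the tert-butyl group of the acetal-lactone). The key step creates no stereocentre.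

Key step: step 11

Assumption: the carbinol carbon formed in step 4 (later C6) is carried as a mixture of epimers, because step 10 oxidises it to the ketone; descriptors are given for the other centres only.

**Route**

Step 1
Reactants: 1 (S)-lactic acid; 2 pivalaldehyde
Product: 3 (2S,5S)-2-tert-butyl-5-methyl-1,3-dioxolan-4-one
Conditions: TsOH·H2O (cat.), H2SO4 (cat.), pentane, reflux, Dean–Stark; recrystallisation at −78 °C
Reagents that add atoms: pivalaldehyde 2, CC(C)(C)C=O
Why: Acid-catalysed acetalisation with azeotropic removal of water should give the cis acetal-lactone, the tert-butyl group settling cis to the methyl group under thermodynamic control (this sets the acetal carbon) and the minor trans isomer being removed by crystallisation.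

Step 2
Reactants: 4 (R)-pent-4-yn-2-ol; 5 chlorotriethylsilane
Product: 6 triethyl{[(2R)-pent-4-yn-2-yl]oxy}silane
Conditions: Et3SiCl, imidazole, CH2Cl2, 0 °C to rt
Reagents that add atoms: chlorotriethylsilane 5, CC[Si](Cl)(CC)CC
Why: Standard silyl ether formation masks the secondary alcohol for the organolithium, acylation and condensation steps without touching the stereocentre.

Step 3
Reactants: 6 triethyl{[(2R)-pent-4-yn-2-yl]oxy}silane; 7 N,N-dimethylformamide
Product: 10 (5R)-5-(triethylsilyloxy)hex-2-ynal, via lithium acetylide 8 (not isolated), via lithium hemiaminolate 9 (not isolated)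
Conditions: n-BuLi, THF, −78 °C; DMF, −78 to 0 °C; inverse quench into aq. KH2PO4/MTBE, 0 °C
Reagents that add atoms: N,N-dimethylformamide 7, CN(C)C=O
Why: Formylation of a lithium acetylide with DMF should give the ynal, because the hemiaminolate persists until the buffered inverse quench, which also keeps the liberated dimethylamine from adding to the ynal.

Step 4
Reactants: 3 (2S,5S)-2-tert-butyl-5-methyl-1,3-dioxolan-4-one; 10 (5R)-5-(triethylsilyloxy)hex-2-ynal
Product: 12 (2S,5R)-2-tert-butyl-5-[(5R)-1-hydroxy-5-(triethylsilyloxy)hex-2-yn-1-yl]-5-methyl-1,3-dioxolan-4-one, via lithium enolate 11 (not isolated)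
Conditions: LiN(i-Pr)2, THF, −78 °C; then 10, −78 °C; AcOH quench
Reagents that add atoms: none
Why: Aldol addition of the lithium enolate of the chiral acetal-lactone (self-regeneration of stereocentres) should occur on the face anti to the tert-butyl group, so the new C–C bond takes the place of the former hydrogen and fixes the quaternary carbon (later C7), while the carbinol carbon forms as an inconsequential mixture.

Step 5
Reactants: 12 the aldol adduct; 13 triethylsilyl trifluoromethanesulfonate
Product: 14 (2S,5R)-5-[(5R)-1,5-bis(triethylsilyloxy)hex-2-yn-1-yl]-2-tert-butyl-5-methyl-1,3-dioxolan-4-one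
Conditions: Et3SiOTf, 2,6-lutidine, CH2Cl2, −78 °C
Reagents that add atoms: triethylsilyl trifluoromethanesulfonate 13, CC[Si](CC)(CC)OS(=O)(=O)C(F)(F)F
Why: Low-temperature silylation with the silyl triflate and a hindered base should cap the hindered propargylic carbinol without retro-aldol cleavage, so that later only the tertiary oxygen is free for acylation.

Step 6
Reactants: 14 the bis(silyl ether) acetal-lactone; 15 methyllithium
Product: 17 (3R,8R)-3-hydroxy-3-methyl-4,8-bis(triethylsilyloxy)non-5-yn-2-one, via lithium hemiketal alkoxide 16 (not isolated)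
Conditions: MeLi, THF, −78 °C; then AcOH, −78 °C to rt
Reagents that add atoms: methyllithium 15, [Li]C
Why: Single addition of an organolithium to a 1,3-dioxolan-4-one should stop at the lithium hemiketal alkoxide 16, which is stable at −78 °C like the adduct of an N-methoxy-N-methylamide and collapses on cold protonation with loss of pivalaldehyde to the tertiary α-hydroxy methyl ketone, the quaternary centre being untouched.

Step 7
Reactants: 17 the α-hydroxy methyl ketone; 18 oleoyl chloride
Product: 19 (3R,8R)-3-methyl-2-oxo-4,8-bis(triethylsilyloxy)non-5-yn-3-yl (9Z)-octadec-9-enoate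
Conditions: oleoyl chloride, DMAP, Et3N, CH2Cl2, 0 to 40 °C
Reagents that add atoms: oleoyl chloride 18, CCCCCCCC/C=C\CCCCCCCC(=O)Cl
Why: DMAP-catalysed acylation through the acylpyridinium ion should esterify the only free hydroxyl, the hindered tertiary α-ketol, while silyl ethers, the alkyne and the quaternary centre (no α-hydrogen) stay unchanged.

Step 8
Reactants: 19 the tertiary oleate; 20 N,N-dimethylformamide dimethyl acetal
Product: 21 (1E,4R,9R)-1-(dimethylamino)-4-methyl-3-oxo-5,9-bis(triethylsilyloxy)dec-1-en-6-yn-4-yl (9Z)-octadec-9-enoate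
Conditions: Me2NCH(OMe)2, PhMe, 80 °C
Reagents that add atoms: N,N-dimethylformamide dimethyl acetal 20, COC(OC)N(C)C
Why: Aminomethylenation of a methyl ketone with DMF dimethyl acetal should give the (E)-enaminone, the methyl group being the only enolisable position because the neighbouring carbon is quaternary.

Step 9
Reactants: 21 the bis(silyl ether) enaminone
Product: 22 (1E,4R,9R)-1-(dimethylamino)-5,9-dihydroxy-4-methyl-3-oxodec-1-en-6-yn-4-yl (9Z)-octadec-9-enoate
Conditions: HF·pyridine, pyridine, THF, 0 °C to rt
Reagents that add atoms: none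
Why: Fluoride-mediated cleavage of both secondary triethylsilyl ethers under buffered, weakly acidic conditions should spare the vinylogous amide, the alkyne and the tertiary ester, since no base is present to trigger acyl migration to the neighbouring carbinol.

Step 10
Reactants: 22 the enaminone diol
Product: 23 (1E,4S,9R)-1-(dimethylamino)-9-hydroxy-4-methyl-3,5-dioxodec-1-en-6-yn-4-yl (9Z)-octadec-9-enoate
Conditions: MnO2 (activated, excess), CH2Cl2, rt
Reagents that add atoms: none
Why: Chemoselective MnO2 oxidation of an activated (propargylic) carbinol should form the ynone and erase the epimer mixture of step 4 while leaving the saturated secondary alcohol of the 2-hydroxypropyl end alone; the descriptor of the quaternary carbon changes to S only because the priorities change.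

Step 11
Reactants: 23 the enaminone–ynone–alcohol
Product: 26 (3R,7R)-3,7-dimethyl-6,8-dioxo-3,4,7,8-tetrahydro-6H-isochromen-7-yl (9Z)-octadec-9-enoate, via aminomethylene cyclohexenedione 24 (not isolated), via cyclic N,O-acetal 25 (not isolated)
Conditions: AcOH/PhMe (1:5), 50 °C
Reagents that add atoms: none
Why: Proposed new method: in warm acetic acid the enaminone α-carbon (future C8a) should add to the β-carbon of the hydrogen-bond-activated ynone (C4a) to give 24 after proton transfer to C5, the C3 hydroxyl should then add to C1 to give the N,O-acetal 25, and acid-assisted β-elimination of dimethylamine (held as its acetate) should leave the C1=C8a enol ether of the target. The closest known reaction types are the Michael addition of enamines and enaminones to ethynyl ketones and quinones (first stage of the Bohlmann–Rahtz pyridine synthesis and of the Nenitzescu indole synthesis) and the acid-induced closure of hydroxy-substituted enaminones to chromones and 4-pyranones with loss of the amine; joining the two in one tether to build a bicyclic vinylogous ester is new. The carbocycle closes in the 6-endo-dig mode (both alkyne carbons C4a and C5 end up in the ring) and the pyran ring in the 6-exo-trig mode on the C1=N iminium bond (6-endo-trig if the neutral enaminone is attacked). No stereocentre is created, since C1 and C8a of 25 become sp2 again on elimination, and C3 and the quaternary C7, which has no α-hydrogen and cannot enolise, are not touched. The step needs carbon- and not oxygen-reactivity of the enaminone and attack at C4a and not at C5; this is secured by the soft, polarised ynone β-carbon, by the quaternary C7 that excludes any competing enol, and by the fact that the hydroxyl cannot reach C1 before the first ring exists (that would be a ten-membered closure). Adventitious hydrolysis of the enaminone to the formyl ketone should not harm the step, because that species can follow the same course.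

**Compound list**

1 | (S)-lactic acid | C[C@H](O)C(=O)O | starting material
2 | pivalaldehyde | CC(C)(C)C=O | starting material
3 | (2S,5S)-2-tert-butyl-5-methyl-1,3-dioxolan-4-one | C[C@@H]1O[C@H](C(C)(C)C)OC1=O | intermediate
4 | (R)-pent-4-yn-2-ol | C#CC[C@@H](C)O | starting material
5 | chlorotriethylsilane | CC[Si](Cl)(CC)CC | starting material
6 | triethyl{[(2R)-pent-4-yn-2-yl]oxy}silane | C#CC[C@@H](C)O[Si](CC)(CC)CC | intermediate
7 | N,N-dimethylformamide | CN(C)C=O | starting material
8 | lithium (4R)-4-(triethylsilyloxy)pent-1-yn-1-ide | [Li+].[C-]#CC[C@@H](C)O[Si](CC)(CC)CC | intermediate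
9 | lithium (5R)-1-(dimethylamino)-5-(triethylsilyloxy)hex-2-yn-1-olate | [Li+].[O-]C(N(C)C)C#CC[C@@H](C)O[Si](CC)(CC)CC | intermediate
10 | (5R)-5-(triethylsilyloxy)hex-2-ynal | O=CC#CC[C@@H](C)O[Si](CC)(CC)CC | intermediate
11 | lithium (2S)-2-tert-butyl-5-methyl-1,3-dioxol-4-olate | [Li+].CC1=C([O-])O[C@@H](C(C)(C)C)O1 | intermediate
12 | (2S,5R)-2-tert-butyl-5-[(5R)-1-hydroxy-5-(triethylsilyloxy)hex-2-yn-1-yl]-5-methyl-1,3-dioxolan-4-one (carbinol epimers) | C[C@]1(C(O)C#CC[C@@H](C)O[Si](CC)(CC)CC)O[C@H](C(C)(C)C)OC1=O | intermediate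
13 | triethylsilyl trifluoromethanesulfonate | CC[Si](CC)(CC)OS(=O)(=O)C(F)(F)F | starting material
14 | (2S,5R)-5-[(5R)-1,5-bis(triethylsilyloxy)hex-2-yn-1-yl]-2-tert-butyl-5-methyl-1,3-dioxolan-4-one | C[C@]1(C(O[Si](CC)(CC)CC)C#CC[C@@H](C)O[Si](CC)(CC)CC)O[C@H](C(C)(C)C)OC1=O | intermediate
15 | methyllithium | [Li]C | starting material
16 | lithium (2S,5R)-5-[(5R)-1,5-bis(triethylsilyloxy)hex-2-yn-1-yl]-2-tert-butyl-4,5-dimethyl-1,3-dioxolan-4-olate | [Li+].C[C@]1(C(O[Si](CC)(CC)CC)C#CC[C@@H](C)O[Si](CC)(CC)CC)O[C@H](C(C)(C)C)OC1(C)[O-] | intermediate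
17 | (3R,8R)-3-hydroxy-3-methyl-4,8-bis(triethylsilyloxy)non-5-yn-2-one | CC(=O)[C@](C)(O)C(O[Si](CC)(CC)CC)C#CC[C@@H](C)O[Si](CC)(CC)CC | intermediate
18 | oleoyl chloride | CCCCCCCC/C=C\CCCCCCCC(=O)Cl | starting material
19 | (3R,8R)-3-methyl-2-oxo-4,8-bis(triethylsilyloxy)non-5-yn-3-yl (9Z)-octadec-9-enoate | CCCCCCCC/C=C\CCCCCCCC(=O)O[C@@](C)(C(C)=O)C(O[Si](CC)(CC)CC)C#CC[C@@H](C)O[Si](CC)(CC)CC | intermediate
20 | N,N-dimethylformamide dimethyl acetal | COC(OC)N(C)C | starting material
21 | (1E,4R,9R)-1-(dimethylamino)-4-methyl-3-oxo-5,9-bis(triethylsilyloxy)dec-1-en-6-yn-4-yl (9Z)-octadec-9-enoate | CCCCCCCC/C=C\CCCCCCCC(=O)O[C@@](C)(C(=O)/C=C/N(C)C)C(O[Si](CC)(CC)CC)C#CC[C@@H](C)O[Si](CC)(CC)CC | intermediate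
22 | (1E,4R,9R)-1-(dimethylamino)-5,9-dihydroxy-4-methyl-3-oxodec-1-en-6-yn-4-yl (9Z)-octadec-9-enoate | CCCCCCCC/C=C\CCCCCCCC(=O)O[C@@](C)(C(=O)/C=C/N(C)C)C(O)C#CC[C@@H](C)O | intermediate
23 | (1E,4S,9R)-1-(dimethylamino)-9-hydroxy-4-methyl-3,5-dioxodec-1-en-6-yn-4-yl (9Z)-octadec-9-enoate | CCCCCCCC/C=C\CCCCCCCC(=O)O[C@@](C)(C(=O)/C=C/N(C)C)C(=O)C#CC[C@@H](C)O | intermediate
24 | (1R)-3-[(dimethylamino)methylidene]-4-[(2R)-2-hydroxypropyl]-1-methyl-2,6-dioxocyclohex-4-en-1-yl (9Z)-octadec-9-enoate | CCCCCCCC/C=C\CCCCCCCC(=O)O[C@]1(C)C(=O)C=C(C[C@@H](C)O)C(=CN(C)C)C1=O | intermediate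
25 | (3R,7R)-1-(dimethylamino)-3,7-dimethyl-6,8-dioxo-3,4,6,7,8,8a-hexahydro-1H-isochromen-7-yl (9Z)-octadec-9-enoate (C1 and C8a unassigned) | CCCCCCCC/C=C\CCCCCCCC(=O)O[C@]1(C)C(=O)C=C2C[C@@H](C)OC(N(C)C)C2C1=O | intermediate
26 | (3R,7R)-3,7-dimethyl-6,8-dioxo-3,4,7,8-tetrahydro-6H-isochromen-7-yl (9Z)-octadec-9-enoate | CCCCCCCC/C=C\CCCCCCCC(=O)O[C@]1(C)C(=O)C=C2C[C@@H](C)OC=C2C1=O | target

**Count and risks**

Total step count: 11. Longest linear sequence: 10 steps (steps 2 to 11, from (R)-pent-4-yn-2-ol).

Step 11 (proposed new method). The cascade may stall at the vinylogous amide stage, or the enaminone may react through oxygen or between molecules instead of closing the carbocycle. The fallback uses known anionic chemistry and builds the rings one after the other. It sets out from 23: hydrolysis of the enaminone with dilute aqueous HCl in THF should give the formyl ketone (4S,9R)-9-hydroxy-4-methyl-1,3,5-trioxodec-6-yn-4-yl (9Z)-octadec-9-enoate F1. Catalytic Cs2CO3 in MeCN at 0 °C should then bring about the intramolecular Michael addition of the 1,3-dicarbonyl carbanion to the ynone (6-endo-dig) to give (1R)-3-formyl-4-[(2R)-2-hydroxypropyl]-1-methyl-2,6-dioxocyclohex-4-en-1-yl (9Z)-octadec-9-enoate F2. Catalytic TsOH·H2O in toluene should close the lactol and dehydrate it, which comes back to the route at 26.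

Step 8. Under the warm, weakly basic condensation conditions the transient enolate of the methyl ketone may attack the neighbouring tertiary ester (acyl transfer towards a furanone), or the ester may be cleaved before aminomethylenation is complete. The fallback makes the enaminone by amine addition to an ynone, with no enolate involved. It sets out from 14: lithium (trimethylsilyl)acetylide in THF at −78 °C, then a cold AcOH quench, should give (4R,9R)-4-hydroxy-4-methyl-5,9-bis(triethylsilyloxy)-1-(trimethylsilyl)deca-1,6-diyn-3-one F3. Acylation with oleoyl chloride, DMAP and Et3N should give (4R,9R)-4-methyl-3-oxo-5,9-bis(triethylsilyloxy)-1-(trimethylsilyl)deca-1,6-diyn-4-yl (9Z)-octadec-9-enoate F4. Dimethylamine in THF/MeOH at 0 °C should add to the ynone with loss of the C-silyl group, which comes back to the route at 21.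

Step 6. The hemiketal alkoxide may collapse in the flask, which would allow a second addition of the organolithium or migration of a silyl group from the secondary to the tertiary oxygen. The fallback opens the acetal-lactone with a nitrogen nucleophile first. It sets out from 14: MeNH(OMe)·HCl and i-PrMgCl in THF at −20 °C should give (2R,7R)-2-hydroxy-N-methoxy-N,2-dimethyl-3,7-bis(triethylsilyloxy)oct-4-ynamide F5. MeMgBr in THF at 0 °C, whose chelated adduct cannot add a second time, should then give the methyl ketone, which comes back to the route at 17.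

**Further compounds**

F1 | step 11 | (4S,9R)-9-hydroxy-4-methyl-1,3,5-trioxodec-6-yn-4-yl (9Z)-octadec-9-enoate | CCCCCCCC/C=C\CCCCCCCC(=O)O[C@@](C)(C(=O)CC=O)C(=O)C#CC[C@@H](C)O
F2 | step 11 | (1R)-3-formyl-4-[(2R)-2-hydroxypropyl]-1-methyl-2,6-dioxocyclohex-4-en-1-yl (9Z)-octadec-9-enoate | CCCCCCCC/C=C\CCCCCCCC(=O)O[C@]1(C)C(=O)C=C(C[C@@H](C)O)C(C=O)C1=O
F3 | step 8 | (4R,9R)-4-hydroxy-4-methyl-5,9-bis(triethylsilyloxy)-1-(trimethylsilyl)deca-1,6-diyn-3-one | C[Si](C)(C)C#CC(=O)[C@](C)(O)C(O[Si](CC)(CC)CC)C#CC[C@@H](C)O[Si](CC)(CC)CC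
F4 | step 8 | (4R,9R)-4-methyl-3-oxo-5,9-bis(triethylsilyloxy)-1-(trimethylsilyl)deca-1,6-diyn-4-yl (9Z)-octadec-9-enoate | CCCCCCCC/C=C\CCCCCCCC(=O)O[C@@](C)(C(=O)C#C[Si](C)(C)C)C(O[Si](CC)(CC)CC)C#CC[C@@H](C)O[Si](CC)(CC)CC
F5 | step 6 | (2R,7R)-2-hydroxy-N-methoxy-N,2-dimethyl-3,7-bis(triethylsilyloxy)oct-4-ynamide | CON(C)C(=O)[C@](C)(O)C(O[Si](CC)(CC)CC)C#CC[C@@H](C)O[Si](CC)(CC)CC
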